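**Retrosynthetic overview**
- The target is traced back to an enal keto ester by acetylation, oxidation of two primary silyl ethers and a global hydride reduction. The enal comes from a 3‑methoxy bicyclo[3.3.1]nonan‑9‑one by loss of methanol.
- Key disconnection: bonds C3–C4 and C5–C6, leading to a 1‑isopropenylcyclopentanol silyl ether (ring C9–C6–C7–C8–C1) whose C1 carries the ester and a dimethyl acetal arm (C2, C3). The feature used is quaternary C5 with its methyl, held between the oxygen-bearing bridge carbon C9, C4 of ring A and C6 of ring B.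
- The cyclopentanol comes from an acyclic keto acid by aldol lactonisation (bond C1–C9), which places the arm, the isopropenyl group and the side chain cis.
- The keto acid comes from (R)‑citronellal by two amine-catalysed Michael additions (C8–C7 to a vinyl ketone, then C2–C1 to the nitroalkene made from the aldehyde carbon).
- Ring order: cyclopentane first (step 7), then ring A and ring B in one operation (step 10).

Key step: step 10

Remark on the chemistry: atoms keep the bicyclo[3.3.1]nonane numbering of the target in every intermediate (C1′ = side-chain methine, C10 = the carbon on C1, C2′ = the carbon on C2).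

Step 1
Reactants: 1 methoxyallene (1‑methoxypropa‑1,2‑diene); 2 acetone
Product: 4 4‑hydroxy‑4‑methylpent‑1‑en‑3‑one, via 3‑methoxy‑2‑methylpenta‑3,4‑dien‑2‑ol 3 (not isolated)
Conditions: n‑BuLi, Et2O, −40 °C; acetone; then 5% aq. H2SO4, 23 °C
Reagents that add atoms: water, O
Why: α‑lithiated methoxyallene acts as an acryloyl anion equivalent that adds to acetone, and acid hydrolysis of the allenyl ether releases the vinyl ketone (no stereocentre).

Step 2
Reactants: 5 (R)‑citronellal; 4 4‑hydroxy‑4‑methylpent‑1‑en‑3‑one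
Product: 6 (2S)‑6‑hydroxy‑6‑methyl‑2‑[(2R)‑6‑methylhept‑5‑en‑2‑yl]‑5‑oxoheptanal
Conditions: (S)‑2‑[diphenyl(trimethylsilyloxy)methyl]pyrrolidine (10 mol%), ethyl 3,4‑dihydroxybenzoate (20 mol%), CH2Cl2, 4 °C
Reagents that add atoms: none
Why: enamine-catalysed Michael addition of an aldehyde to a vinyl ketone, in which the diarylmethyl group of the (S)‑catalyst shields one face of the E‑enamine so that C8 is formed (S) under catalyst control, the remote C1′ centre having little influence.

Step 3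
Reactants: 6 the Michael adduct; 7 nitromethane
Product: 9 (6S,7E)‑2‑hydroxy‑2‑methyl‑6‑[(2R)‑6‑methylhept‑5‑en‑2‑yl]‑8‑nitrooct‑7‑en‑3‑one, via nitro alcohol 8 (not isolated)
Conditions: MeNO2, TMG (10 mol%), THF, 0 °C; then DCC, CuCl (5 mol%), Et2O, 23 °C
Reagents that add atoms: none
Why: Henry reaction of the aldehyde followed by carbodiimide dehydration of the secondary nitro alcohol gives the thermodynamically preferred E‑nitroalkene, while the tertiary α‑hydroxy ketone does not react and the mild base should leave C8 untouched.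

Step 4
Reactants: 9 the hydroxy nitroalkene
Product: 10 (6S,7E)‑2‑methyl‑6‑[(2R)‑6‑methylhept‑5‑en‑2‑yl]‑8‑nitroocta‑1,7‑dien‑3‑one
Conditions: methyl N‑(triethylammoniosulfonyl)carbamate, benzene, 50 °C
Reagents that add atoms: none
Why: dehydration by syn‑elimination of the tertiary sulfamate ester, for which only the methyl hydrogens are available, so the isopropenyl ketone is the only alkene that can form and the neutral conditions spare the nitroalkene.

Step 5
Reactants: 10 the nitro dienone; 11 3‑[(tert‑butyldimethylsilyl)oxy]propanal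
Product: 13 dimethyl acetal of the (2R,3S,4S) nitro aldehyde, via nitro aldehyde 12 (not isolated)
Conditions: (R)‑2‑[diphenyl(trimethylsilyloxy)methyl]pyrrolidine (10 mol%), 4‑nitrophenol (10 mol%), toluene, 23 °C; then HC(OMe)3, PPTS, MeOH, 23 °C
Reagents that add atoms: trimethyl orthoformate, COC(OC)OC
Why: enamine-catalysed Michael addition to the nitroalkene (far more electrophilic than the α‑methyl enone), in which the (R)‑catalyst fixes C2 as (R) and the synclinal transition state gives the syn C1 centre, followed by acetalisation in the same flask to stop epimerisation at C2; C1 becomes planar again in step 7.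

Step 6
Reactants: 13 the nitro acetal
Product: 14 (2S,3S)‑2‑[(2R)‑1‑{[tert‑butyl(dimethyl)silyl]oxy}‑3,3‑dimethoxypropan‑2‑yl]‑7‑methyl‑3‑[(2R)‑6‑methylhept‑5‑en‑2‑yl]‑6‑oxooct‑7‑enoic acid
Conditions: NaNO2, AcOH, DMSO, 35 °C
Reagents that add atoms: sodium nitrite, [Na+].[O-]N=O
Why: nitrosative oxidation of a primary nitroalkane to the carboxylic acid (through the nitrolic acid and nitrile oxide) in weakly acidic DMSO, which the acetal, silyl ether and enone should tolerate; no stereocentre is touched.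

Step 7
Reactants: 14 the keto acid
Product: 15 cis‑fused bicyclic β‑lactone (6‑oxabicyclo[3.2.0]heptan‑7‑one; lactone oxygen on C9, carbonyl on C1; isopropenyl, C2 arm and C8 side chain on the face opposite the lactone)
Conditions: 2‑bromo‑1‑propylpyridinium triflate, 4‑pyrrolidinopyridine, iPr2NEt, CH2Cl2, 23 °C (slow addition of 14)
Reagents that add atoms: none
Why: nucleophile-catalysed aldol lactonisation of a keto acid, in which the acylpyridinium gives a planar ammonium enolate at C1 without enolising the ketone, A1,3 strain holds H8 in the enolate plane so that C9 bonds on the face of C7 and anti to the side chain (arm cis to side chain), and β‑lactone closure requires O9 and the carboxyl carbon cis (isopropenyl cis to the arm).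

Step 8
Reactants: 15 the β‑lactone
Product: 16 methyl (1R,2S,5S)‑1‑[(2R)‑1‑{[tert‑butyl(dimethyl)silyl]oxy}‑3,3‑dimethoxypropan‑2‑yl]‑2‑hydroxy‑5‑[(2R)‑6‑methylhept‑5‑en‑2‑yl]‑2‑(prop‑1‑en‑2‑yl)cyclopentane‑1‑carboxylate
Conditions: K2CO3, MeOH, 0 °C
Reagents that add atoms: methanol, CO
Why: methanolysis of the strained β‑lactone at the acyl carbon (the alkyl carbon C9 is tertiary) keeps C1 and C9 as set, and short contact at 0 °C should limit retro-aldol opening.

Step 9
Reactants: 16 the hydroxy ester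
Product: 17 the trimethylsilyl ether of 16 (cascade precursor; same configurations)
Conditions: 1‑(trimethylsilyl)imidazole, CH2Cl2, 40 °C
Reagents that add atoms: 1‑(trimethylsilyl)imidazole, C[Si](C)(C)n1ccnc1
Why: silylation of the hindered tertiary alcohol with a neutral silyl donor that does not ionise the dimethyl acetal.

Step 10
Reactants: 17 the silyl ether acetal
Product: 20 methyl (1R,2R,3S,5R,8S)‑2‑({[tert‑butyl(dimethyl)silyl]oxy}methyl)‑3‑methoxy‑5‑methyl‑8‑[(2R)‑6‑methylhept‑5‑en‑2‑yl]‑9‑oxobicyclo[3.3.1]nonane‑1‑carboxylate, via oxocarbenium ion 18 (not isolated), via tertiary cation 19 (not isolated)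
Conditions: SnCl4, 2,6‑di‑tert‑butyl‑4‑methylpyridine, CH2Cl2, −78 → −40 °C
Reagents that add atoms: none
Why: Proposed new method: SnCl4 removes one methoxy group of the acetal to give the (E)‑oxocarbenium ion 18; C4 of the isopropenyl group attacks C3 through a six-membered chair (6‑endo closure of ring A, bond C3–C4) to give the tertiary C5 cation 19, and C6 then shifts from C9 to C5 (pinacol ring enlargement of the cyclopentane, which closes ring B through bond C5–C6) as the silyl group leaves and C9 becomes the ketone. The closest known reaction is the Prins–pinacol ring-enlarging cyclopentane annulation of 1‑alkenylcycloalkanol silyl ethers with a tethered acetal, which migrates the tether-bearing ring carbon and gives fused bicycles; a shift of the remote ring methylene to a bridged bicyclo[3.3.1]nonan‑9‑one has not been shown. C5 is set by the bicyclic constraint, because C6 stays on the face of ring A that it occupied at C9 (cis to C8), and C3 is set by the equatorial methoxy group of the chair and is erased in step 11. The step needs C6 and not C1 to migrate: the arm and the isopropenyl group are cis, C1 is a quaternary carbon made electron-poor by its ester, and the C2 configuration places CH2OTBS equatorial only in the chair in which the C9–C6 bond is axial and parallel to the empty orbital at C5 while the methoxycarbonyl group is axial at C1. The hindered base removes adventitious acid so that the side-chain alkene and the silyl ethers should be left untouched.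

Step 11
Reactants: 20 the bicyclic keto ester
Product: 23 methyl (1R,5R,8S)‑2‑formyl‑5‑methyl‑8‑[(2R)‑6‑methylhept‑5‑en‑2‑yl]‑9‑oxobicyclo[3.3.1]non‑2‑ene‑1‑carboxylate, via primary alcohol 21 (not isolated), via methoxy aldehyde 22 (not isolated)
Conditions: HF·pyridine, pyridine, THF, 0 °C; then triacetoxyperiodinane (DMP), CH2Cl2, 0 °C; then DBU, 23 °C
Reagents that add atoms: none
Why: fluoride cleavage of the primary silyl ether, periodinane oxidation and E1cB loss of methanol from the β‑methoxy aldehyde give the enal; the alcohol is oxidised at once because it can lactonise onto the cis ester, and C2 and C3 both become sp2.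

Step 12
Reactants: 23 the enal keto ester
Product: 24 (1S,5R,8S,9R)‑1,2‑bis(hydroxymethyl)‑5‑methyl‑8‑[(2R)‑6‑methylhept‑5‑en‑2‑yl]bicyclo[3.3.1]non‑2‑en‑9‑ol
Conditions: iBu2AlH, CH2Cl2, −78 → 0 °C
Reagents that add atoms: none
Why: hydride reduction of the enal (1,2), the ester and the ketone, in which hydride reaches C9 from the face of the unsaturated bridge (ring A has no axial hydrogen at C2 and presents only H4, whereas the ring B face is screened by axial H6 and H8), so the hydroxyl ends syn to ring B as in the target.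

Step 13
Reactants: 24 the triol
Product: 26 (1S,5R,8S,9R)‑5‑methyl‑8‑[(2R)‑6‑methylhept‑5‑en‑2‑yl]‑1,2‑bis{[(triethylsilyl)oxy]methyl}bicyclo[3.3.1]non‑2‑en‑9‑yl acetate, via bis‑silyl ether 25 (not isolated)
Conditions: Et3SiCl, Et3N, DMAP, CH2Cl2, −40 °C; then Ac2O, DMAP, 23 → 40 °C
Reagents that add atoms: chlorotriethylsilane, CC[Si](Cl)(CC)CC; acetic anhydride, CC(=O)OC(C)=O
Why: the two primary alcohols are silylated selectively on steric grounds and the hindered C9 alcohol is then acetylated by DMAP catalysis, without change at any stereocentre.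

Step 14
Reactants: 26 the bis‑silyl ether acetate
Product: 27 (1R,5R,8S,9R)‑1,2‑diformyl‑5‑methyl‑8‑[(2R)‑6‑methylhept‑5‑en‑2‑yl]bicyclo[3.3.1]non‑2‑en‑9‑yl acetate (target)
Conditions: (COCl)2, DMSO, CH2Cl2, −78 → −40 °C; then Et3N, → 0 °C
Reagents that add atoms: none
Why: Swern oxidation, in which the chlorosulfonium salt converts primary triethylsilyl ethers directly into aldehydes, so both formyl groups appear without a free hydroxy aldehyde that would close to a lactol, and the acetate and the quaternary C1 are not affected.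

**Compound list**
1 | methoxyallene | COC=C=C | starting material
2 | acetone | CC(C)=O | starting material
3 | 3‑methoxy‑2‑methylpenta‑3,4‑dien‑2‑ol | CC(C)(O)C(OC)=C=C | intermediate
4 | 4‑hydroxy‑4‑methylpent‑1‑en‑3‑one | C=CC(=O)C(C)(C)O | intermediate
5 | (R)‑citronellal | C[C@H](CCC=C(C)C)CC=O | starting material
6 | (2S)‑6‑hydroxy‑6‑methyl‑2‑[(2R)‑6‑methylhept‑5‑en‑2‑yl]‑5‑oxoheptanal | O=C[C@H]([C@H](C)CCC=C(C)C)CCC(=O)C(C)(C)O | intermediate
7 | nitromethane | C[N+](=O)[O-] | starting material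
8 | (6S)‑2,7‑dihydroxy‑2‑methyl‑6‑[(2R)‑6‑methylhept‑5‑en‑2‑yl]‑8‑nitrooctan‑3‑one (both C7 epimers) | OC(C[N+](=O)[O-])[C@H]([C@H](C)CCC=C(C)C)CCC(=O)C(C)(C)O | intermediate
9 | (6S,7E)‑2‑hydroxy‑2‑methyl‑6‑[(2R)‑6‑methylhept‑5‑en‑2‑yl]‑8‑nitrooct‑7‑en‑3‑one | [O-][N+](=O)/C=C/[C@H]([C@H](C)CCC=C(C)C)CCC(=O)C(C)(C)O | intermediate
10 | (6S,7E)‑2‑methyl‑6‑[(2R)‑6‑methylhept‑5‑en‑2‑yl]‑8‑nitroocta‑1,7‑dien‑3‑one | [O-][N+](=O)/C=C/[C@H]([C@H](C)CCC=C(C)C)CCC(=O)C(C)=C | intermediate
11 | 3‑[(tert‑butyldimethylsilyl)oxy]propanal | O=CCCO[Si](C)(C)C(C)(C)C | starting material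
12 | (2R,3S,4S)‑2‑({[tert‑butyl(dimethyl)silyl]oxy}methyl)‑8‑methyl‑4‑[(2R)‑6‑methylhept‑5‑en‑2‑yl]‑3‑(nitromethyl)‑7‑oxonon‑8‑enal | O=C[C@@H](CO[Si](C)(C)C(C)(C)C)[C@H]([C@H]([C@H](C)CCC=C(C)C)CCC(=O)C(C)=C)C[N+](=O)[O-] | intermediate
13 | dimethyl acetal of 12 (same centres) | COC(OC)[C@@H](CO[Si](C)(C)C(C)(C)C)[C@H]([C@H]([C@H](C)CCC=C(C)C)CCC(=O)C(C)=C)C[N+](=O)[O-] | intermediate
14 | (2S,3S)‑2‑[(2R)‑1‑{[tert‑butyl(dimethyl)silyl]oxy}‑3,3‑dimethoxypropan‑2‑yl]‑7‑methyl‑3‑[(2R)‑6‑methylhept‑5‑en‑2‑yl]‑6‑oxooct‑7‑enoic acid | COC(OC)[C@@H](CO[Si](C)(C)C(C)(C)C)[C@H]([C@H]([C@H](C)CCC=C(C)C)CCC(=O)C(C)=C)C(=O)O | intermediate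
15 | cis‑fused β‑lactone (O9–C10 lactone; isopropenyl, C2 arm and side chain cis) | C=C(C)[C@@]12CC[C@@H]([C@H](C)CCC=C(C)C)[C@@]1(C(=O)O2)[C@H](CO[Si](C)(C)C(C)(C)C)C(OC)OC | intermediate
16 | methyl (1R,2S,5S)‑1‑[(2R)‑1‑{[tert‑butyl(dimethyl)silyl]oxy}‑3,3‑dimethoxypropan‑2‑yl]‑2‑hydroxy‑5‑[(2R)‑6‑methylhept‑5‑en‑2‑yl]‑2‑(prop‑1‑en‑2‑yl)cyclopentane‑1‑carboxylate | C=C(C)[C@@]1(O)CC[C@@H]([C@H](C)CCC=C(C)C)[C@@]1(C(=O)OC)[C@H](CO[Si](C)(C)C(C)(C)C)C(OC)OC | intermediate
17 | trimethylsilyl ether of 16 | C=C(C)[C@@]1(O[Si](C)(C)C)CC[C@@H]([C@H](C)CCC=C(C)C)[C@@]1(C(=O)OC)[C@H](CO[Si](C)(C)C(C)(C)C)C(OC)OC | intermediate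
18 | (E)‑oxocarbenium ion at C3 | C=C(C)[C@@]1(O[Si](C)(C)C)CC[C@@H]([C@H](C)CCC=C(C)C)[C@@]1(C(=O)OC)[C@H](CO[Si](C)(C)C(C)(C)C)/C=[O+]/C | intermediate
19 | cis‑fused bicyclic C5 cation (ring A closed) | C[Si](C)(C)O[C@@]12[C+](C)C[C@H](OC)[C@@H](CO[Si](C)(C)C(C)(C)C)[C@]1(C(=O)OC)[C@H]([C@H](C)CCC=C(C)C)CC2 | intermediate
20 | methyl (1R,2R,3S,5R,8S)‑2‑({[tert‑butyl(dimethyl)silyl]oxy}methyl)‑3‑methoxy‑5‑methyl‑8‑[(2R)‑6‑methylhept‑5‑en‑2‑yl]‑9‑oxobicyclo[3.3.1]nonane‑1‑carboxylate | O=C1[C@@]2(C)C[C@H](OC)[C@@H](CO[Si](C)(C)C(C)(C)C)[C@]1(C(=O)OC)[C@H]([C@H](C)CCC=C(C)C)CC2 | intermediate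
21 | 2‑hydroxymethyl analogue of 20 (configurations as in 20) | O=C1[C@@]2(C)C[C@H](OC)[C@@H](CO)[C@]1(C(=O)OC)[C@H]([C@H](C)CCC=C(C)C)CC2 | intermediate
22 | 2‑formyl‑3‑methoxy analogue of 20 (configurations as in 20) | O=C1[C@@]2(C)C[C@H](OC)[C@@H](C=O)[C@]1(C(=O)OC)[C@H]([C@H](C)CCC=C(C)C)CC2 | intermediate
23 | methyl (1R,5R,8S)‑2‑formyl‑5‑methyl‑8‑[(2R)‑6‑methylhept‑5‑en‑2‑yl]‑9‑oxobicyclo[3.3.1]non‑2‑ene‑1‑carboxylate | O=C1[C@@]2(C)CC=C(C=O)[C@]1(C(=O)OC)[C@H]([C@H](C)CCC=C(C)C)CC2 | intermediate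
24 | (1S,5R,8S,9R)‑1,2‑bis(hydroxymethyl)‑5‑methyl‑8‑[(2R)‑6‑methylhept‑5‑en‑2‑yl]bicyclo[3.3.1]non‑2‑en‑9‑ol | O[C@@H]1[C@@]2(C)CC=C(CO)[C@]1(CO)[C@H]([C@H](C)CCC=C(C)C)CC2 | intermediate
25 | bis(triethylsilyl) ether of 24 at the two primary hydroxyls | O[C@@H]1[C@@]2(C)CC=C(CO[Si](CC)(CC)CC)[C@]1(CO[Si](CC)(CC)CC)[C@H]([C@H](C)CCC=C(C)C)CC2 | intermediate
26 | C9 acetate of 25 | CC(=O)O[C@@H]1[C@@]2(C)CC=C(CO[Si](CC)(CC)CC)[C@]1(CO[Si](CC)(CC)CC)[C@H]([C@H](C)CCC=C(C)C)CC2 | intermediate
27 | (1R,5R,8S,9R)‑1,2‑diformyl‑5‑methyl‑8‑[(2R)‑6‑methylhept‑5‑en‑2‑yl]bicyclo[3.3.1]non‑2‑en‑9‑yl acetate | CC(=O)O[C@@H]1[C@@]2(C)CC=C(C=O)[C@]1(C=O)[C@H]([C@H](C)CCC=C(C)C)CC2 | target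

**Step count**
Total: 14 steps. Longest linear sequence: 14 steps (methoxyallene to 27; 13 steps from (R)‑citronellal).

**Steps most likely to fail**

Step 10 (key step). The shift may go to the tether-bearing C1 (ring contraction to a fused hydrindanone), or cation 19 may lose a proton before any shift.

Step 7. Enolisation of the hindered α,α‑disubstituted acyl unit may be slow, so that the activated acid is lost to ketene dimerisation or intermolecular acylation. The fallback sets out from keto acid 14 and returns at 16.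
- Coupling with thiophenol (DCC, DMAP) gives S‑phenyl thioester F1.
- Soft enolisation (MgBr2·OEt2, iPr2NEt, CH2Cl2) is selective for the more acidic thioester over the ketone and closes the ring by an intramolecular thioester aldol under the same A1,3 and chelate control, giving hydroxy thioester F2.
- Methanolysis (K2CO3, MeOH, 0 °C) gives 16.

Step 6. Nitrosation may attack the electron-rich side-chain alkene, or the acetal may be lost in acetic acid. The fallback sets out from nitro acetal 13 and returns at 14.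
- A reductive Nef reaction (NaOMe, MeOH; then TiCl3 buffered with aq. NH4OAc) gives aldehyde F3.
- Pinnick oxidation (NaClO2, NaH2PO4, 2‑methylbut‑2‑ene, t‑BuOH/H2O) gives 14.

**Further compounds**
F1 | step 7 | S‑phenyl thioester of 14 | COC(OC)[C@@H](CO[Si](C)(C)C(C)(C)C)[C@H]([C@H]([C@H](C)CCC=C(C)C)CCC(=O)C(C)=C)C(=O)Sc1ccccc1
F2 | step 7 | S‑phenyl thioester analogue of 16 | C=C(C)[C@@]1(O)CC[C@@H]([C@H](C)CCC=C(C)C)[C@@]1(C(=O)Sc2ccccc2)[C@H](CO[Si](C)(C)C(C)(C)C)C(OC)OC
F3 | step 6 | aldehyde from 13 (CH2NO2 replaced by CHO) | COC(OC)[C@@H](CO[Si](C)(C)C(C)(C)C)[C@H]([C@H]([C@H](C)CCC=C(C)C)CCC(=O)C(C)=C)C=O
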